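**Retrosynthetic overview**
1. Target = 18-acetoxylabd-8(17)-en-15-oic acid. The last operations acetylate O18, remove a benzyl group, and erase a temporary C3 ketone (Wolff–Kishner) and a temporary C2 ester (Krapcho).
2. Key disconnection C2–C3: ring A is closed last by Dieckmann condensation of a diester on ring B (arm C10–CH2CH2CO2Et, arm C5–CH(CH3)CO2Et). In the same flask the β-keto ester dianion is alkylated at C4 with the C18 carbon.
3. Enabling feature: C2–C3 lies next to the quaternary C4 that carries the oxygenated C18, so a carbonyl can be parked at C3 and an ester at C2. The two arms on C5 and C10 are trans on ring B, so only a trans-decalin can form, and the axial C10 methyl steers the C4 alkylation.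
4. Ring B comes from 2-methylcyclohex-2-enone: CBS reduction, Johnson–Claisen (C5), allylic oxidation, homoenolate conjugate addition (C10), Mukaiyama aldol/dehydration/hydrogenation (C9 side chain), Wittig (C17).
5. Side chain C11–C15 with C13 comes from (R)-methyl hydrogen 3-methylglutarate. Ring order: ring B is purchased, ring A is formed in the key step.

Key step: step 12

Remark: the target is read as (4R,5R,9S,10R,13S)-18-acetoxylabd-8(17)-en-15-oic acid; labdane numbering (C1 to C20, C10 methyl β) is used for locants in the bicyclic names and in the reasoning.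

**Route**

Step 1
Reactants: 1 (R)-5-methoxy-3-methyl-5-oxopentanoic acid
Product: 3 (S)-4-methyloxan-2-one, via (S)-5-hydroxy-3-methylpentanoic acid 2 (not isolated)
Conditions: LiBH4, THF, 0 °C to reflux; then 2 M HCl, rt
Reagents that add atoms: none
Why: Chemoselective borohydride reduction of the ester beside the lithium carboxylate, then acid-promoted lactonisation of the 5-hydroxy acid, should give the δ-lactone; the stereocentre (C13 of the target) is not touched.

Step 2
Reactants: 3 (S)-4-methyloxan-2-one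
Product: 5 benzyl (S)-5-hydroxy-3-methylpentanoate, via potassium (S)-5-hydroxy-3-methylpentanoate 4 (not isolated)
Conditions: KOH (1.0 equiv), MeOH/H2O, rt, evaporate; BnBr, DMF, rt; used at once
Reagents that add atoms: potassium hydroxide, [K+].[OH-]; benzyl bromide, BrCc1ccccc1
Why: Saponification opens the lactone and the carboxylate is O-alkylated by benzyl bromide (SN2) before it can relactonise, giving an ester that is later removed by hydrogenolysis.

Step 3
Reactants: 5 benzyl (S)-5-hydroxy-3-methylpentanoate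
Product: 6 benzyl (S)-3-methyl-5-oxopentanoate
Conditions: Dess–Martin periodinane, NaHCO3, CH2Cl2, rt
Reagents that add atoms: none
Why: Dess–Martin oxidation of the primary alcohol stops at the aldehyde under neutral conditions that leave the benzyl ester and the β-stereocentre alone.

Step 4
Reactants: 7 2-methylcyclohex-2-en-1-one
Product: 8 (S)-2-methylcyclohex-2-en-1-ol
Conditions: (R)-2-methyl-CBS-oxazaborolidine (10 mol %), BH3·SMe2, THF, −20 °C; MeOH
Reagents that add atoms: none
Why: Corey–Bakshi–Shibata reduction in which the alkenyl flank acts as the large group, so the (R)-catalyst should deliver hydride to give the (S)-carbinol (the future C9 oxygen on the β face).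

Step 5
Reactants: 8 (S)-2-methylcyclohex-2-en-1-ol
Product: 10 ethyl 2-[(1S)-2-methylcyclohex-2-en-1-yl]propanoate (both epimers at the ester α-carbon), via mixed ketene acetal 9 (not isolated)
Conditions: triethyl orthopropionate (5 equiv), EtCO2H (cat.), 140 °C, EtOH distilled off
Reagents that add atoms: triethyl orthopropionate, CCC(OCC)(OCC)OCC
Why: Johnson–Claisen rearrangement; the suprafacial [3,3] shift transfers the carbinol configuration to C5 (new C4–C5 bond on the face the oxygen leaves), while C4 stays an inconsequential mixture that is planarised later.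

Step 6
Reactants: 10 ethyl 2-[(1S)-2-methylcyclohex-2-en-1-yl]propanoate
Product: 11 ethyl 2-[(1S)-2-methyl-4-oxocyclohex-2-en-1-yl]propanoate
Conditions: Rh2(cap)4 (dirhodium tetracaprolactamate, 1 mol %), t-BuOOH (aq., 5 equiv), K2CO3 (0.5 equiv), CH2Cl2, rt
Reagents that add atoms: tert-butyl hydroperoxide, CC(C)(C)OO
Why: Rhodium-catalysed allylic C–H oxidation at the only secondary allylic methylene (C8) should give the conjugated enone without touching C5.

Step 7
Reactants: 11 ethyl 2-[(1S)-2-methyl-4-oxocyclohex-2-en-1-yl]propanoate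
Product: 12 ethyl 2-[(1S,2S)-2-(3-ethoxy-3-oxopropyl)-2-methyl-4-(trimethylsilyloxy)cyclohex-3-en-1-yl]propanoate
Conditions: (1-ethoxycyclopropoxy)trimethylsilane (2.2 equiv), ZnCl2 (1.1 equiv), Et2O, rt; then CuBr·SMe2 (5 mol %), HMPA, THF, 11, 0 °C to rt; non-aqueous work-up
Reagents that add atoms: (1-ethoxycyclopropoxy)trimethylsilane, CCOC1(CC1)O[Si](C)(C)C
Why: Copper-catalysed conjugate addition of a zinc homoenolate, made in the flask together with the chlorotrimethylsilane that accelerates the addition and traps the enolate; attack anti to the pseudo-axial C5 substituent should set the quaternary C10 with the new arm trans to the C5 arm and leave a regiodefined silyl enol ether.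

Step 8
Reactants: 12 ethyl 2-[(1S,2S)-2-(3-ethoxy-3-oxopropyl)-2-methyl-4-(trimethylsilyloxy)cyclohex-3-en-1-yl]propanoate; 6 benzyl (S)-3-methyl-5-oxopentanoate
Product: 13 benzyl (3S)-5-[(2S,3S)-2-(3-ethoxy-3-oxopropyl)-3-(1-ethoxy-1-oxopropan-2-yl)-2-methyl-6-oxocyclohexyl]-5-hydroxy-3-methylpentanoate
Conditions: TiCl4, CH2Cl2, −78 °C; aq. NaHCO3
Reagents that add atoms: none
Why: Mukaiyama aldol addition of the regiodefined silyl enol ether forms the C9–C11 bond; the two new stereocentres are removed in the next two steps.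

Step 9
Reactants: 13 benzyl (3S)-5-[(2S,3S)-2-(3-ethoxy-3-oxopropyl)-3-(1-ethoxy-1-oxopropan-2-yl)-2-methyl-6-oxocyclohexyl]-5-hydroxy-3-methylpentanoate
Product: 15 benzyl (3S)-5-[(2S,3S)-2-(3-ethoxy-3-oxopropyl)-3-(1-ethoxy-1-oxopropan-2-yl)-2-methyl-6-oxocyclohexylidene]-3-methylpentanoate, via mesylate 14 (not isolated)
Conditions: MsCl, Et3N, CH2Cl2, 0 °C; then DBU, rt
Reagents that add atoms: none
Why: Mesylation and base-induced elimination (E1cB) complete an aldol condensation to the exocyclic enone, whose alkene geometry is irrelevant.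

Step 10
Reactants: 15 benzyl (3S)-5-[(2S,3S)-2-(3-ethoxy-3-oxopropyl)-3-(1-ethoxy-1-oxopropan-2-yl)-2-methyl-6-oxocyclohexylidene]-3-methylpentanoate
Product: 16 (3S)-5-[(1R,2S,3S)-2-(3-ethoxy-3-oxopropyl)-3-(1-ethoxy-1-oxopropan-2-yl)-2-methyl-6-oxocyclohexyl]-3-methylpentanoic acid
Conditions: H2 (1 atm), 10% Pd/C, EtOAc, rt
Reagents that add atoms: none
Why: Catalytic hydrogenation should add hydrogen from the α face opposite the axial C10 methyl (9α-H, equatorial side chain, also the thermodynamic epimer next to the ketone), and hydrogenolysis removes the benzyl ester.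

Step 11
Reactants: 16 (3S)-5-[(1R,2S,3S)-2-(3-ethoxy-3-oxopropyl)-3-(1-ethoxy-1-oxopropan-2-yl)-2-methyl-6-oxocyclohexyl]-3-methylpentanoic acid
Product: 17 (3S)-5-[(1S,2S,3S)-2-(3-ethoxy-3-oxopropyl)-3-(1-ethoxy-1-oxopropan-2-yl)-2-methyl-6-methylidenecyclohexyl]-3-methylpentanoic acid
Conditions: Ph3PCH3Br (4 equiv), KOtBu (3.9 equiv), THF, 0 °C (ylide preformed); then 16, 0 °C to rt
Reagents that add atoms: methyltriphenylphosphonium bromide, C[P+](c1ccccc1)(c1ccccc1)c1ccccc1.[Br-]
Why: Wittig methylenation of the ketone installs C17; the preformed ylide should not attack the carboxylate or the ethyl esters.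

Step 12
Reactants: 17 (3S)-5-[(1S,2S,3S)-2-(3-ethoxy-3-oxopropyl)-3-(1-ethoxy-1-oxopropan-2-yl)-2-methyl-6-methylidenecyclohexyl]-3-methylpentanoic acid
Product: 19 18-(benzyloxy)-2-(ethoxycarbonyl)-3-oxolabd-8(17)-en-15-oic acid, via β-keto ester sodium enolate 18 (not isolated)
Conditions: NaH (3.3 equiv), EtOH (cat.), THF, 0 to 50 °C; then LDA (1.3 equiv), −78 to 0 °C; BnOCH2Cl (2.4 equiv), −78 to −20 °C; aq. HCl
Reagents that add atoms: benzyl chloromethyl ether, ClCOCc1ccccc1
Why: Sodium hydride forms the ester enolates reversibly, and the enolate at C2 (α to the ester of the C10 arm) adds to the C3 ester of the C5 arm and expels ethoxide, a Dieckmann condensation that closes ring A in the 6-exo-trig mode. The alternative closure (C4 enolate on the other ester) would give a β-keto ester without an acidic hydrogen between the carbonyl groups and reverts, whereas the wanted product is drained as its sodium enolate 18. The ring closure creates no stereocentre that must be controlled, because the two arms are trans-diequatorial on the chair of ring B and can only span a trans-decalin. LDA then removes the C4 hydrogen of 18 and the more reactive C4 carbanion is alkylated by benzyl chloromethyl ether, the closest known types being the sodium hydride Dieckmann cyclisation and the γ-alkylation of β-keto ester dianions. The new quaternary centre C4 is controlled by the axial C10 methyl group, which is 1,3-diaxial to the β face of C4, so the electrophile should enter from the α face (equatorial CH2OBn, axial CH3). The step needs site selectivity for C4 over C2 and oxygen and facial selectivity at C4; the first is secured by the dianion (the carbanion formed last reacts first), the second by the angular methyl group, and excess electrophile makes up for what ethoxide consumes.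

Step 13
Reactants: 19 18-(benzyloxy)-2-(ethoxycarbonyl)-3-oxolabd-8(17)-en-15-oic acid
Product: 20 18-(benzyloxy)-3-oxolabd-8(17)-en-15-oic acid
Conditions: LiCl, H2O, DMSO, 150 °C
Reagents that add atoms: none
Why: Krapcho dealkoxycarbonylation removes the temporary ester at C2 of the β-keto ester.

Step 14
Reactants: 20 18-(benzyloxy)-3-oxolabd-8(17)-en-15-oic acid
Product: 22 18-(benzyloxy)labd-8(17)-en-15-oic acid, via hydrazone 21 (not isolated)
Conditions: N2H4·H2O, KOH, diethylene glycol, 130 °C then 200 °C; aq. HCl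
Reagents that add atoms: none
Why: Wolff–Kishner reduction through the hydrazone erases the temporary C3 carbonyl; the benzyl ether, the carboxylate and the isolated alkene should survive hot hydroxide.

Step 15
Reactants: 22 18-(benzyloxy)labd-8(17)-en-15-oic acid
Product: 23 18-hydroxylabd-8(17)-en-15-oic acid
Conditions: Li, NH3 (l), THF, −78 °C; NH4Cl
Reagents that add atoms: none
Why: Dissolving-metal cleavage of the benzyl ether; the unconjugated 1,1-disubstituted alkene and the lithium carboxylate should not be reduced.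

Step 16
Reactants: 23 18-hydroxylabd-8(17)-en-15-oic acid
Product: 24 (4R,5R,9S,10R,13S)-18-acetoxylabd-8(17)-en-15-oic acid
Conditions: Ac2O, pyridine, DMAP (cat.), CH2Cl2, rt; then H2O/NaHCO3, acidify to pH 3
Reagents that add atoms: acetic anhydride, CC(=O)OC(C)=O
Why: DMAP-catalysed acetylation of the primary alcohol; the mixed anhydride formed at the acid is hydrolysed during aqueous work-up.

**Compound list**
1 | (R)-5-methoxy-3-methyl-5-oxopentanoic acid ((R)-methyl hydrogen 3-methylglutarate) | OC(=O)C[C@@H](C)CC(=O)OC | starting material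
2 | (S)-5-hydroxy-3-methylpentanoic acid | OCC[C@H](C)CC(=O)O | intermediate
3 | (S)-4-methyloxan-2-one | O=C1C[C@@H](C)CCO1 | intermediate
4 | potassium (S)-5-hydroxy-3-methylpentanoate | OCC[C@H](C)CC(=O)[O-].[K+] | intermediate
5 | benzyl (S)-5-hydroxy-3-methylpentanoate | OCC[C@H](C)CC(=O)OCc1ccccc1 | intermediate
6 | benzyl (S)-3-methyl-5-oxopentanoate | O=CC[C@H](C)CC(=O)OCc1ccccc1 | intermediate
7 | 2-methylcyclohex-2-en-1-one | CC1=CCCCC1=O | starting material
8 | (S)-2-methylcyclohex-2-en-1-ol | CC1=CCCC[C@@H]1O | intermediate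
9 | mixed ketene acetal, (S)-6-[(1-ethoxyprop-1-en-1-yl)oxy]-1-methylcyclohex-1-ene | CC=C(OCC)O[C@H]1CCCC=C1C | intermediate
10 | ethyl 2-[(1S)-2-methylcyclohex-2-en-1-yl]propanoate (epimers at the ester α-carbon) | CC1=CCCC[C@H]1C(C)C(=O)OCC | intermediate
11 | ethyl 2-[(1S)-2-methyl-4-oxocyclohex-2-en-1-yl]propanoate | O=C1C=C(C)[C@H](C(C)C(=O)OCC)CC1 | intermediate
12 | ethyl 2-[(1S,2S)-2-(3-ethoxy-3-oxopropyl)-2-methyl-4-(trimethylsilyloxy)cyclohex-3-en-1-yl]propanoate | C[Si](C)(C)OC1=C[C@@](C)(CCC(=O)OCC)[C@H](C(C)C(=O)OCC)CC1 | intermediate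
13 | benzyl (3S)-5-[(2S,3S)-2-(3-ethoxy-3-oxopropyl)-3-(1-ethoxy-1-oxopropan-2-yl)-2-methyl-6-oxocyclohexyl]-5-hydroxy-3-methylpentanoate (mixture at ring C1 and chain C5) | O=C1CC[C@@H](C(C)C(=O)OCC)[C@](C)(CCC(=O)OCC)C1C(O)C[C@H](C)CC(=O)OCc2ccccc2 | intermediate
14 | 5-methanesulfonate of 13 | O=C1CC[C@@H](C(C)C(=O)OCC)[C@](C)(CCC(=O)OCC)C1C(OS(C)(=O)=O)C[C@H](C)CC(=O)OCc2ccccc2 | intermediate
15 | benzyl (3S)-5-[(2S,3S)-2-(3-ethoxy-3-oxopropyl)-3-(1-ethoxy-1-oxopropan-2-yl)-2-methyl-6-oxocyclohexylidene]-3-methylpentanoate (alkene geometry not defined) | O=C1CC[C@@H](C(C)C(=O)OCC)[C@](C)(CCC(=O)OCC)C1=CC[C@H](C)CC(=O)OCc2ccccc2 | intermediate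
16 | (3S)-5-[(1R,2S,3S)-2-(3-ethoxy-3-oxopropyl)-3-(1-ethoxy-1-oxopropan-2-yl)-2-methyl-6-oxocyclohexyl]-3-methylpentanoic acid | O=C1CC[C@@H](C(C)C(=O)OCC)[C@](C)(CCC(=O)OCC)[C@H]1CC[C@H](C)CC(=O)O | intermediate
17 | (3S)-5-[(1S,2S,3S)-2-(3-ethoxy-3-oxopropyl)-3-(1-ethoxy-1-oxopropan-2-yl)-2-methyl-6-methylidenecyclohexyl]-3-methylpentanoic acid | C=C1CC[C@@H](C(C)C(=O)OCC)[C@](C)(CCC(=O)OCC)[C@H]1CC[C@H](C)CC(=O)O | intermediate
18 | ring A β-keto ester, 2-(ethoxycarbonyl)-3-oxo-18-norlabd-8(17)-en-15-oic acid (5α-H, 9α-H, 10β-CH3, 13S; C2 and C4 not defined; sodium enolate in the flask) | C=C1CC[C@H]2C(C)C(=O)C(C(=O)OCC)C[C@]2(C)[C@H]1CC[C@H](C)CC(=O)O | intermediate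
19 | 18-(benzyloxy)-2-(ethoxycarbonyl)-3-oxolabd-8(17)-en-15-oic acid (4α-CH2OBn, 4β-CH3; C2 not defined) | C=C1CC[C@H]2[C@](C)(COCc3ccccc3)C(=O)C(C(=O)OCC)C[C@]2(C)[C@H]1CC[C@H](C)CC(=O)O | intermediate
20 | 18-(benzyloxy)-3-oxolabd-8(17)-en-15-oic acid | C=C1CC[C@H]2[C@](C)(COCc3ccccc3)C(=O)CC[C@]2(C)[C@H]1CC[C@H](C)CC(=O)O | intermediate
21 | C3 hydrazone of 20 | C=C1CC[C@H]2[C@](C)(COCc3ccccc3)C(=NN)CC[C@]2(C)[C@H]1CC[C@H](C)CC(=O)O | intermediate
22 | (4R,5R,9S,10R,13S)-18-(benzyloxy)labd-8(17)-en-15-oic acid | C=C1CC[C@H]2[C@](C)(COCc3ccccc3)CCC[C@]2(C)[C@H]1CC[C@H](C)CC(=O)O | intermediate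
23 | (4R,5R,9S,10R,13S)-18-hydroxylabd-8(17)-en-15-oic acid | C=C1CC[C@H]2[C@](C)(CO)CCC[C@]2(C)[C@H]1CC[C@H](C)CC(=O)O | intermediate
24 | (4R,5R,9S,10R,13S)-18-acetoxylabd-8(17)-en-15-oic acid | C=C1CC[C@H]2[C@](C)(COC(C)=O)CCC[C@]2(C)[C@H]1CC[C@H](C)CC(=O)O | target

**Step count and risks**

Total step count: 16. Longest linear sequence: 13 steps (steps 4 to 16, from 2-methylcyclohex-2-en-1-one); the side-chain aldehyde takes 3 steps.

Most likely to fail:

1. Step 7. The β-carbon C10 is flanked by the branched C5 substituent, so the conjugate addition may be slow, may be diverted to 1,2-addition, or may lose facial control. The fallback sets out from 11 and returns at 15. A Hosomi–Sakurai allylation (allyltrimethylsilane, TiCl4, CH2Cl2, −78 °C) should add the allyl group anti to the C5 arm, and the titanium enolate is trapped in the same flask with aldehyde 6 to give benzyl (3S)-5-[(2S,3S)-3-(1-ethoxy-1-oxopropan-2-yl)-2-methyl-6-oxo-2-(prop-2-en-1-yl)cyclohexyl]-5-hydroxy-3-methylpentanoate F4. Mesylation and elimination with DBU give the exocyclic enone benzyl (3S)-5-[(2S,3S)-3-(1-ethoxy-1-oxopropan-2-yl)-2-methyl-6-oxo-2-(prop-2-en-1-yl)cyclohexylidene]-3-methylpentanoate F5. Hydroboration of the terminal alkene with 9-BBN and oxidation with NaBO3 give the primary alcohol, the 2-(3-hydroxypropyl) analogue of F5, F6. CrO3/H2SO4 in acetone gives the carboxylic acid, the 2-(2-carboxyethyl) analogue of F5, F7. Esterification with EtI and K2CO3 in DMF gives 15.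

2. Step 12. The ring closure may stay incomplete or reopen by retro-Claisen cleavage, the dianion may be quenched or O-alkylated, or the facial bias at C4 may be insufficient. The fallback sets out from 17 and returns at 20. Dieckmann cyclisation with KOtBu in THF and acidic work-up gives isolated 18. Krapcho dealkoxycarbonylation (LiCl, H2O, DMSO, 150 °C) gives 3-oxo-18-norlabd-8(17)-en-15-oic acid F8. Kinetic enolisation towards C2 (LDA, TMSCl, −78 °C) gives its C2–C3 trimethylsilyl enol ether F9, and Saegusa–Ito dehydrogenation with Pd(OAc)2 in MeCN gives 3-oxo-18-norlabda-1,8(17)-dien-15-oic acid F10. This cross-conjugated enone can be deprotonated only at C4 (LDA, 2.2 equiv), and alkylation with benzyl chloromethyl ether from the α face gives 18-(benzyloxy)-3-oxolabda-1,8(17)-dien-15-oic acid F11. Conjugate reduction with [(Ph3P)CuH]6 in toluene gives 20.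

3. Step 6. Oxidation may start at the wrong allylic site (C5–H or the methyl group), and the γ-hydrogen at C5 of the product may epimerise through the dienol. The fallback sets out from 10 and returns at 11. Epoxidation with mCPBA gives ethyl 2-(1-methyl-7-oxabicyclo[4.1.0]heptan-2-yl)propanoate F1. Opening at the secondary carbon with sodium phenylselenide (PhSeSePh, NaBH4, EtOH) gives ethyl 2-[2-hydroxy-2-methyl-3-(phenylselanyl)cyclohexyl]propanoate F2. Oxidation with H2O2 and selenoxide syn-elimination give the tertiary allylic alcohol ethyl 2-(2-hydroxy-2-methylcyclohex-3-en-1-yl)propanoate F3. Oxidative 1,3-transposition with pyridinium chlorochromate (C5H5NH[CrO3Cl]) in CH2Cl2 gives 11. The ring stereocentre of 10 is carried through unchanged.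

**Further compounds**
F1 | step 6 | ethyl 2-(1-methyl-7-oxabicyclo[4.1.0]heptan-2-yl)propanoate (ring stereocentre as in 10) | CC12OC1CCC[C@H]2C(C)C(=O)OCC
F2 | step 6 | ethyl 2-[2-hydroxy-2-methyl-3-(phenylselanyl)cyclohexyl]propanoate | CC1(O)C([Se]c2ccccc2)CCC[C@H]1C(C)C(=O)OCC
F3 | step 6 | ethyl 2-(2-hydroxy-2-methylcyclohex-3-en-1-yl)propanoate | CC1(O)C=CCC[C@H]1C(C)C(=O)OCC
F4 | step 7 | benzyl (3S)-5-[(2S,3S)-3-(1-ethoxy-1-oxopropan-2-yl)-2-methyl-6-oxo-2-(prop-2-en-1-yl)cyclohexyl]-5-hydroxy-3-methylpentanoate | O=C1CC[C@@H](C(C)C(=O)OCC)[C@](C)(CC=C)C1C(O)C[C@H](C)CC(=O)OCc2ccccc2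
F5 | step 7 | benzyl (3S)-5-[(2S,3S)-3-(1-ethoxy-1-oxopropan-2-yl)-2-methyl-6-oxo-2-(prop-2-en-1-yl)cyclohexylidene]-3-methylpentanoate | O=C1CC[C@@H](C(C)C(=O)OCC)[C@](C)(CC=C)C1=CC[C@H](C)CC(=O)OCc2ccccc2
F6 | step 7 | 2-(3-hydroxypropyl) analogue of F5 | O=C1CC[C@@H](C(C)C(=O)OCC)[C@](C)(CCCO)C1=CC[C@H](C)CC(=O)OCc2ccccc2
F7 | step 7 | 2-(2-carboxyethyl) analogue of F5 | O=C1CC[C@@H](C(C)C(=O)OCC)[C@](C)(CCC(=O)O)C1=CC[C@H](C)CC(=O)OCc2ccccc2
F8 | step 12 | 3-oxo-18-norlabd-8(17)-en-15-oic acid (C4 not defined) | C=C1CC[C@H]2C(C)C(=O)CC[C@]2(C)[C@H]1CC[C@H](C)CC(=O)O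
F9 | step 12 | C2–C3 trimethylsilyl enol ether of F8 | C=C1CC[C@H]2C(C)C(O[Si](C)(C)C)=CC[C@]2(C)[C@H]1CC[C@H](C)CC(=O)O
F10 | step 12 | 3-oxo-18-norlabda-1,8(17)-dien-15-oic acid | C=C1CC[C@H]2C(C)C(=O)C=C[C@]2(C)[C@H]1CC[C@H](C)CC(=O)O
F11 | step 12 | 18-(benzyloxy)-3-oxolabda-1,8(17)-dien-15-oic acid | C=C1CC[C@H]2[C@](C)(COCc3ccccc3)C(=O)C=C[C@]2(C)[C@H]1CC[C@H](C)CC(=O)O
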